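The numbers in the tables are simulated for substances that don't exist.

In a one-step world free catalyst and impurity would meet one for one, and a run charged with more free catalyst than impurity would keep its surplus, the share of the charged free catalyst that exceeds the impurity charged: 28.3% in the flask. We must decide whether this charge, stopped at 8.0 h, is worth making for its remaining right-handed substrate.

the same everywhere: left-handed substrate 0.050 M; right-handed substrate 0.050 M; gas 2.8 mM (held); impurity 33 µM

|  | free catalyst | remark | time |
|---|---|---|---|
| amber | 23 µM | run made earlier |  |
| green | 34 µM | run made earlier |  |
| flask | 46 µM |  | 8.0 h |

| run | time / h | left-handed substrate / % | right-handed substrate / % |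
|---|---|---|---|
| amber | 1.33 | 38.4 | 44.7 |
| amber | 2.50 | 39.1 | 44.8 |
| amber | 4.00 | 38.4 | 44.8 |
| amber | 5.00 | 38.2 | 44.5 |
| green | 0.417 | 38.4 | 44.8 |
| green | 0.833 | 32.9 | 42.8 |
| green | 2.00 | 27.4 | 38.7 |
| green | 5.00 | 21.3 | 34.6 |

(standard deviation of a reading: 0.3 percentage points)

1. part of the left-handed substrate and right-handed substrate charged together that has reacted at 8.0 h
2. excess of left-handed product over right-handed product in the product at 8.0 h
3. excess of right-handed substrate over left-handed substrate among what is left of the two at 8.0 h

- free catalyst is single-handed; left-handed substrate and right-handed substrate are mirror images of each other, charged as a racemate, each of them at the stated concentration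
- at the start none of reagent is dissolved
- what was read earlier has a scatter of 0.3 percentage points, one standard deviation
- steps under discussion: free catalyst -> spent catalyst B; reagent + free catalyst + left-handed substrate -> free catalyst + left-handed product; gas <-> reagent; reagent + free catalyst + right-handed substrate -> free catalyst + right-handed product; free catalyst + impurity -> spent catalyst A
- an excess is the difference of the two amounts in percent of their sum
- an excess is below zero if the other one leads

Write Φ for minus the logarithm of the fraction of left-handed substrate left. The amber run charges less free catalyst than impurity and stands still at a mean Φ of 0.261. We assume that Φ grows in step with the logarithmic fall of the impurity, and amber then gives a ratio of 0.218. The last green reading gives a selectivity factor of 2.32.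

Green's surplus is 2.94%, and between its last two readings its Φ climbs on average by 0.0839 h⁻¹. Scaling that climb to the flask by the concentration by which free catalyst exceeds impurity gives a first answer of Φ = 8.73. Going round once more, the ratio puts green's unconsumed impurity at 6.36% and then 2.01% of its charge. On this reckoning free catalyst in green averaged 7.00% of its charge over that stretch, more than the surplus. With this correction, and with the early burst added as the ratio times ln(1/surplus), we estimate Φ = 3.94 for the flask. Our reckoning leaves 0.971% left-handed and 9.13% right-handed substrate, so 89.9% has reacted and the substrate excess is 80.8%. We would charge the flask as written.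

The forecast says 91% (80% to 96%), a product excess of 8.3% (4% to 17%) and a substrate excess of 83.4% (62% to 93%), on the ground that "The flask keeps about 13 µM of catalyst". Our reacted part and our substrate excess lie below its central figures.

The flask gives 91.2% reacted, a product excess of 8.13% and a substrate excess of 84.0%.

    free catalyst → spent catalyst B (k = 0.0120 h⁻¹)
    reagent + free catalyst + left-handed substrate → free catalyst + left-handed product (k = 1.50 × 10⁷ L² mol⁻² h⁻¹)
    gas ⇌ reagent, rate k3*(csat - [reagent]) (kL = 130 h⁻¹)
    reagent + free catalyst + right-handed substrate → free catalyst + right-handed product (k = 6.40 × 10⁶ L² mol⁻² h⁻¹)
    free catalyst + impurity → spent catalyst A (k = 1.70 × 10⁵ L mol⁻¹ h⁻¹)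

At 8.00 h the flask has 0% of its impurity left and holds 71.7% of its catalyst as spent catalyst A, 25.5% as free catalyst and 2.76% as spent catalyst B, so the last two together make 28.3% against a surplus of 28.3%. The neighbour charged with 1.2 × 10⁻⁵ M of free catalyst has less than its impurity, and one-for-one counting leaves 63.6% of that impurity unmet. That neighbour holds 64% of its impurity at 8.00 h, with free catalyst at 0% and 7.07% reacted.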